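**Strategy.** Ring numbering: C1 ring ketone, C2 acyl-bearing, C3/C5 enol carbons, C4 monoprenyl, C6 diprenyl. The plan cuts C1–C2 (Claisen), then C3–C4 and the C5–O link. The propionyl carbonyl, C2 and C3 are one propionylketene unit, and propionyl C=O/C3/C5 form a 1,3,5-triketone that a 4-pyranone ring can store. In one thermal operation the ketene, freed from an ethyl dioxinone, bonds to C4 of a silyl enol ether and its acyl oxygen closes on C5, giving the pyranone. The enol ether precursor is a fully prenylated β-keto ester that already contains C4, C5, the quaternary C6 and the C1 ester.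

Key step: step 5

Remark: the target is a β-triketone whose enol tautomers interconvert freely; the last step delivers this system, and it is listed as the tautomer with hydroxyl groups on C3 and C5.

**Step 1**
Reactants: 1 methyl acetoacetate; 2 1-bromo-3-methylbut-2-ene (prenyl bromide)
Product: 3 methyl 7-methyl-3-oxooct-6-enoate
Conditions: NaH, THF, 0 °C; n-BuLi, 0 °C; 2 (1.0 equiv), 0 °C to rt; then 1 M HCl
Reagents that add atoms: none
Why: Huckin–Weiler dianion alkylation: NaH removes the C2 proton, n-BuLi then removes a γ-methyl proton, and the more basic terminal carbanion alone should take up the allylic bromide by SN2 attack at its primary carbon.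

**Step 2**
Reactants: 3 methyl 7-methyl-3-oxooct-6-enoate; 2 1-bromo-3-methylbut-2-ene (2.5 equiv)
Product: 4 methyl 7-methyl-2,2-bis(3-methylbut-2-enyl)-3-oxooct-6-enoate
Conditions: NaH (2.4 equiv), THF, 0 °C; 2, 0 to 50 °C
Reagents that add atoms: none
Why: Acetoacetic ester alkylation run twice in one flask: the sodium enolate of the doubly activated C2 position is a soft carbon nucleophile that should take up two allylic bromides by SN2, while NaH does not ionise the γ-methylene, so the quaternary carbon with both prenyl groups is set.

**Step 3**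
Reactants: 4 methyl 7-methyl-2,2-bis(3-methylbut-2-enyl)-3-oxooct-6-enoate
Product: 5 methyl (3Z)-7-methyl-2,2-bis(3-methylbut-2-enyl)-3-(trimethylsilyloxy)octa-3,6-dienoate
Conditions: LiN(i-Pr)2, THF, −78 °C; Me3SiCl, Et3N, −78 to 0 °C; pentane, filtration, short pad of Et3N-deactivated silica
Reagents that add atoms: chlorotrimethylsilane, C[Si](C)(C)Cl
Why: Kinetic enolisation and O-silylation: the ketone has α-hydrogens only on the side away from the quaternary carbon, so one regioisomeric enolate can form, the bulky acyl substituent should favour the Z geometry (silyloxy group and C5 methylene on the same side), and the hard silyl chloride traps it on oxygen.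

**Step 4**
Reactants: 6 2,2,6-trimethyl-4H-1,3-dioxin-4-one
Product: 7 6-ethyl-2,2-dimethyl-4H-1,3-dioxin-4-one
Conditions: LiN(i-Pr)2, THF, −78 °C; MeI, HMPA, −78 to −40 °C
Reagents that add atoms: iodomethane, CI
Why: Vinylogous enolate alkylation: deprotonation of the 6-methyl group gives the lithium dienolate, which in the presence of the dipolar co-solvent should be methylated at the exocyclic γ-carbon, and the low temperature prevents fragmentation of the dienolate.

**Step 5**
Reactants: 5 methyl (3Z)-7-methyl-2,2-bis(3-methylbut-2-enyl)-3-(trimethylsilyloxy)octa-3,6-dienoate (limiting); 7 6-ethyl-2,2-dimethyl-4H-1,3-dioxin-4-one (2.5 equiv)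
Product: 10 methyl 2-[6-ethyl-3-(3-methylbut-2-enyl)-4-oxo-4H-pyran-2-yl]-5-methyl-2-(3-methylbut-2-enyl)hex-4-enoate, via propionylketene 8 (not isolated), via silyloxydihydropyranone cycloadduct 9 (not isolated)
Conditions: toluene (0.5 M in 5), 110 °C, 7 added over 4 h by syringe pump; then pyridinium p-toluenesulfonate (cat.), 60 °C
Reagents that add atoms: none
Why: At 110 °C dioxinone 7 loses acetone by retro-[4+2] to give propionylketene 8, whose O=C–C=C unit is an electron-poor 1-oxadiene. Its ketene carbon (future C3) bonds to the nucleophilic β-carbon of enol ether 5 (C4) while the acyl oxygen bonds to the silyloxy carbon (C5), an inverse-demand hetero-Diels–Alder addition of the kind known for acylketenes with enol ethers, ketene acetals and enamines. The one new ring, the six-membered oxygen heterocycle, is closed by this [4+2] cycloaddition itself (if the addition is stepwise, by 6-endo attack of the enolate oxygen on the silyloxycarbenium carbon), and β-elimination of trimethylsilanol from adduct 9, completed by the trace of mild acid, gives the conjugated 4-pyranone. The two stereocenters of 9 are transient (cis from suprafacial addition to the Z enol ether) and both are erased, so no stereocontrol is needed. Regiochemistry is fixed by polarity and by the substrate, since C4 is the only nucleophilic carbon of 5 and C6 is already quaternary, and the prenyl olefins and the ester are inert to acylketenes. Capture in preference to ketene dimerisation is favoured by feeding 7 slowly and in excess into a concentrated solution of 5, the excess also covering ketene consumed by the silanol set free.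

**Step 6**
Reactants: 10 methyl 2-[6-ethyl-3-(3-methylbut-2-enyl)-4-oxo-4H-pyran-2-yl]-5-methyl-2-(3-methylbut-2-enyl)hex-4-enoate
Product: 12 postlupulone (3,5-dihydroxy-4,6,6-tris(3-methylbut-2-enyl)-2-propanoylcyclohexa-2,4-dien-1-one), via triketo ester 11 (not isolated)
Conditions: KOH (6 equiv), MeOH–H2O (10:1), degassed, Ar, 50 °C; then cold 1 M HCl to pH 3
Reagents that add atoms: water, O (delivered as hydroxide of KOH, [K+].[OH-])
Why: Hydroxide adds in conjugate fashion to the unhindered ethyl-bearing carbon of the 4-pyranone and the ring opens (retro-oxa-Michael) to triketo ester 11 as its dienolate, in which every ketone is tied up in an enolate so that the methyl ester is the only electrophile left for the C2 carbanion, whose 6-exo-trig Claisen (Dieckmann) closure, helped by the gem-diprenyl effect, should end in the stable enolate of the β-triketone; hydroxide is used because dry methoxide would open the ring only to a methyl enol ether that cannot supply the C2 nucleophile.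

**Compound list**

1 | methyl acetoacetate | COC(=O)CC(C)=O | starting material
2 | 1-bromo-3-methylbut-2-ene (prenyl bromide) | CC(C)=CCBr | starting material
3 | methyl 7-methyl-3-oxooct-6-enoate | COC(=O)CC(=O)CCC=C(C)C | intermediate
4 | methyl 7-methyl-2,2-bis(3-methylbut-2-enyl)-3-oxooct-6-enoate | COC(=O)C(CC=C(C)C)(CC=C(C)C)C(=O)CCC=C(C)C | intermediate
5 | methyl (3Z)-7-methyl-2,2-bis(3-methylbut-2-enyl)-3-(trimethylsilyloxy)octa-3,6-dienoate | COC(=O)C(CC=C(C)C)(CC=C(C)C)/C(O[Si](C)(C)C)=C/CC=C(C)C | intermediate
6 | 2,2,6-trimethyl-4H-1,3-dioxin-4-one | CC1=CC(=O)OC(C)(C)O1 | starting material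
7 | 6-ethyl-2,2-dimethyl-4H-1,3-dioxin-4-one | CCC1=CC(=O)OC(C)(C)O1 | intermediate
8 | propionylketene (pent-1-ene-1,3-dione) | CCC(=O)C=C=O | intermediate
9 | methyl 2-[6-ethyl-3-(3-methylbut-2-enyl)-4-oxo-2-(trimethylsilyloxy)-3,4-dihydro-2H-pyran-2-yl]-5-methyl-2-(3-methylbut-2-enyl)hex-4-enoate, racemic, silyloxy group and ring prenyl group cis (one enantiomer drawn) | CCC1=CC(=O)[C@@H](CC=C(C)C)[C@](O1)(O[Si](C)(C)C)C(CC=C(C)C)(CC=C(C)C)C(=O)OC | intermediate
10 | methyl 2-[6-ethyl-3-(3-methylbut-2-enyl)-4-oxo-4H-pyran-2-yl]-5-methyl-2-(3-methylbut-2-enyl)hex-4-enoate | CCC1=CC(=O)C(CC=C(C)C)=C(O1)C(CC=C(C)C)(CC=C(C)C)C(=O)OC | intermediate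
11 | methyl 2,2,4-tris(3-methylbut-2-enyl)-3,5,7-trioxononanoate (C4 enolisable, drawn as the triketo form) | CCC(=O)CC(=O)C(CC=C(C)C)C(=O)C(CC=C(C)C)(CC=C(C)C)C(=O)OC | intermediate
12 | postlupulone, 3,5-dihydroxy-4,6,6-tris(3-methylbut-2-enyl)-2-propanoylcyclohexa-2,4-dien-1-one | CCC(=O)C1=C(O)C(CC=C(C)C)=C(O)C(CC=C(C)C)(CC=C(C)C)C1=O | target

**Step count.** Total: 6 steps. Longest linear sequence: 5 steps (steps 1, 2, 3, 5, 6); the dioxinone branch is 1 step (step 4).

**Steps most likely to fail**

1. Step 5. The acylketene may dimerise or be consumed by the liberated silanol faster than the crowded, trisubstituted enol ether captures it. The enol ether may also be protodesilylated back to the ketone or suffer a thermal [3,3] shift of an α-prenyl group during the long heating. Fallback, setting out from keto ester 4 and returning at pyranone 10: the lithium enolate of 4 (LiN(SiMe3)2, THF, −78 °C) would add to commercial pent-2-ynal to give the β-hydroxy ynone methyl 4-(1-hydroxypent-2-ynyl)-7-methyl-2,2-bis(3-methylbut-2-enyl)-3-oxooct-6-enoate F1. Dess–Martin periodinane (NaHCO3, CH2Cl2) would oxidise it to the ynedione methyl 7-methyl-2,2-bis(3-methylbut-2-enyl)-3-oxo-4-(pent-2-ynoyl)oct-6-enoate F2. The enol oxygen of F2 would then close by 6-endo-dig conjugate addition (K2CO3, MeCN, rt), an isomerisation that gives 10 without any ketene.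

2. Step 6. Opening of the trialkylated pyranone may be slow, so that saponification of the ester, retro-Claisen cleavage of the open tricarbonyl chain or autoxidation of the enolate competes with the C1–C2 closure. Fallback, setting out from keto ester 4 and returning at target 12, closes the ring before the propionyl group is present. Soft enolisation of 4 (MgBr2·OEt2, i-Pr2NEt, CH2Cl2) and C-acetylation with acetyl chloride would give methyl 2,2,4-tris(3-methylbut-2-enyl)-3,5-dioxohexanoate F3. Its dianion (LiN(i-Pr)2, 2.2 equiv, THF, −78 to 0 °C) would undergo Dieckmann closure of the terminal carbanion onto the ester to give the deacyl ring 3,5-dihydroxy-4,6,6-tris(3-methylbut-2-enyl)cyclohexa-2,4-dien-1-one F4. C-Acylation of F4 at C2 with propionic acid (DCC, DMAP, CH2Cl2; O-acylation followed by DMAP-induced O-to-C acyl shift) would give 12.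

3. Step 4. The lithium dienolate may fragment on warming, or be methylated at the ring α-carbon or twice, giving mixtures that are hard to separate from 7. Fallback, setting out from methyl acetoacetate 1 and returning at dioxinone 7: dianion methylation of 1 (NaH; n-BuLi; MeI, THF, 0 °C) would give methyl 3-oxopentanoate F5. Cold saponification (NaOH, H2O, 0 °C; acidification at 0 °C) would give 3-oxopentanoic acid F6. Condensation of F6 with acetone (Ac2O, H2SO4 cat., 0 °C) would close the dioxinone ring to give 7.

**Further compounds**

F1 | step 5 | methyl 4-(1-hydroxypent-2-ynyl)-7-methyl-2,2-bis(3-methylbut-2-enyl)-3-oxooct-6-enoate (mixture of diastereomers) | CCC#CC(O)C(CC=C(C)C)C(=O)C(CC=C(C)C)(CC=C(C)C)C(=O)OC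
F2 | step 5 | methyl 7-methyl-2,2-bis(3-methylbut-2-enyl)-3-oxo-4-(pent-2-ynoyl)oct-6-enoate | CCC#CC(=O)C(CC=C(C)C)C(=O)C(CC=C(C)C)(CC=C(C)C)C(=O)OC
F3 | step 6 | methyl 2,2,4-tris(3-methylbut-2-enyl)-3,5-dioxohexanoate | COC(=O)C(CC=C(C)C)(CC=C(C)C)C(=O)C(CC=C(C)C)C(C)=O
F4 | step 6 | 3,5-dihydroxy-4,6,6-tris(3-methylbut-2-enyl)cyclohexa-2,4-dien-1-one | O=C1C=C(O)C(CC=C(C)C)=C(O)C1(CC=C(C)C)CC=C(C)C
F5 | step 4 | methyl 3-oxopentanoate | CCC(=O)CC(=O)OC
F6 | step 4 | 3-oxopentanoic acid | CCC(=O)CC(O)=O
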